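The C40 retro-polyene is cut at the C13–C14 sp2–sp2 single bond, where the methyl-bearing end of the C12=C13 alkene meets the disubstituted (E)-C14=C15 alkene. The key step hydrozirconates the terminal C14≡C15 alkyne of a C22 polyenyne carrying ring B (the 3',5'-diol ring). In the same flask it couples the resulting (E)-alkenylzirconocene, under Pd(PPh3)4/ZnCl2 catalysis, with a C18 alkenyl iodide carrying ring A (iodine on C13). The C14=C15 alkene and the C13–C14 bond thus arise together. Both halves come from one cyclohexanone whose exocyclic C6=C7 geometry is fixed by a Ti(OiPr)4/i-PrMgCl-mediated alkyne–ester cyclisation.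

Key step: step 23

Remark: carotenoid numbering is used (ring A = C1–C6 with the C4=C5 bond, ring B = C1'–C6' with the 5'-hydroxyl); compounds 1, 7, 20 and 25 are taken as purchased; in SMILES the cyclopentadienyl ligands on zirconium are drawn as σ-bonded rings.

Step 1
Reactants: 1 2,2-dimethylpent-4-enal
Product: 2 3,3-dimethylhex-5-en-1-yne
Conditions: dimethyl (1-diazo-2-oxopropyl)phosphonate, K2CO3, MeOH, 0 °C to rt
Reagents that add atoms: dimethyl (1-diazo-2-oxopropyl)phosphonate CC(=O)C(=[N+]=[N-])P(=O)(OC)OC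
Why: Seyferth–Gilbert homologation with the Ohira–Bestmann reagent should convert the non-enolisable aldehyde into the terminal alkyne under mild base that leaves the alkene untouched.

Step 2
Reactants: 2 3,3-dimethylhex-5-en-1-yne
Product: 4 trimethyl(3,3-dimethylhex-5-en-1-yn-1-yl)silane, via lithium acetylide 3 (not isolated)
Conditions: n-BuLi, THF, −78 °C; then Me3SiCl, −78 °C to rt
Reagents that add atoms: chlorotrimethylsilane C[Si](C)(C)Cl
Why: Deprotonation and C-silylation of the acetylide installs the silyl group that caps the alkyne for the titanium step and later becomes the handle for iodination.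

Step 3
Reactants: 4 trimethyl(3,3-dimethylhex-5-en-1-yn-1-yl)silane
Product: 6 3,3-dimethyl-5-(trimethylsilyl)pent-4-ynal, via ozonide 5 (not isolated)
Conditions: O3, CH2Cl2, −78 °C; then PPh3, −78 °C to rt
Reagents that add atoms: ozone [O-][O+]=O
Why: Ozonolysis with reductive work-up should cleave the terminal alkene much faster than the hindered silyl-capped alkyne and unveil the aldehyde that becomes C3.

Step 4
Reactants: 6 3,3-dimethyl-5-(trimethylsilyl)pent-4-ynal; 7 ethyl diazoacetate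
Product: 8 ethyl 5,5-dimethyl-3-oxo-7-(trimethylsilyl)hept-6-ynoate
Conditions: SnCl2 (10 mol %), CH2Cl2, rt
Reagents that add atoms: none
Why: Roskamp reaction: SnCl2-catalysed addition of the diazoester to the aldehyde, 1,2-hydride shift and loss of N2 should give the β-keto ester directly.

Step 5
Reactants: 8 ethyl 5,5-dimethyl-3-oxo-7-(trimethylsilyl)hept-6-ynoate
Product: 9 ethyl (3S)-3-hydroxy-5,5-dimethyl-7-(trimethylsilyl)hept-6-ynoate
Conditions: H2 (10 bar), RuCl2[(S)-BINAP] (1 mol %), EtOH, 50 °C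
Reagents that add atoms: none
Why: Noyori asymmetric hydrogenation of a β-keto ester: RuCl2[(S)-BINAP] should reduce the chelated ketone from one face to set the (3S)-carbinol (C3 of both rings), and the hindered silyl-capped alkyne should survive.

Step 6
Reactants: 9 ethyl (3S)-3-hydroxy-5,5-dimethyl-7-(trimethylsilyl)hept-6-ynoate
Product: 10 ethyl (3S)-3-[(tert-butyldimethylsilyl)oxy]-5,5-dimethyl-7-(trimethylsilyl)hept-6-ynoate
Conditions: t-BuMe2SiCl, imidazole, DMF, rt
Reagents that add atoms: tert-butyl(chloro)dimethylsilane CC(C)(C)[Si](C)(C)Cl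
Why: Standard silylation protects the secondary alcohol as a robust ether for the organometallic steps ahead.

Step 7
Reactants: 10 ethyl (3S)-3-[(tert-butyldimethylsilyl)oxy]-5,5-dimethyl-7-(trimethylsilyl)hept-6-ynoate
Product: 12 (2E,5S)-5-[(tert-butyldimethylsilyl)oxy]-3,3-dimethyl-2-[(trimethylsilyl)methylidene]cyclohexan-1-one, via alkenyltitanium 11 (not isolated)
Conditions: Ti(OiPr)4 (1.3 equiv), i-PrMgCl (2.6 equiv), Et2O, −78 to −50 °C, then to 0 °C; saturated aq. NH4Cl
Reagents that add atoms: none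
Why: Intramolecular nucleophilic acyl substitution mediated by Ti(OiPr)4/i-PrMgCl: the divalent-titanium propene complex exchanges onto the alkyne, the titanacyclopropene attacks the tethered ester through the tether-bearing carbon with loss of ethoxide (6-exo ring closure), and protonolysis of the C7–Ti bond leaves H cis to the carbonyl, so the syn addition locks the silyl group cis to the CMe2 carbon (E).

Step 8
Reactants: 12 (2E,5S)-5-[(tert-butyldimethylsilyl)oxy]-3,3-dimethyl-2-[(trimethylsilyl)methylidene]cyclohexan-1-one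
Product: 14 triethyl{[(1R,2E,5S)-5-[(tert-butyldimethylsilyl)oxy]-1,3,3-trimethyl-2-[(trimethylsilyl)methylidene]cyclohexyl]oxy}silane, via lithium alkoxide 13 (not isolated)
Conditions: MeLi, Et2O, −78 °C; then Et3SiOTf, −78 to 0 °C
Reagents that add atoms: methyllithium [Li]C; triethylsilyl trifluoromethanesulfonate CC[Si](CC)(CC)OS(=O)(=O)C(F)(F)F
Why: 1,2-Addition of MeLi to the enone: the axial methyl of the CMe2 group blocks the axial trajectory (as in 3,3,5-trimethylcyclohexanone), so methyl should enter equatorially and the new C5 oxygen becomes axial and trans to the equatorial 3-silyloxy group (5R); the alkoxide is silylated in the same flask.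

Step 9
Reactants: 14 triethyl{[(1R,2E,5S)-5-[(tert-butyldimethylsilyl)oxy]-1,3,3-trimethyl-2-[(trimethylsilyl)methylidene]cyclohexyl]oxy}silane
Product: 15 {[(1R,2E,5S)-5-[(tert-butyldimethylsilyl)oxy]-2-(iodomethylidene)-1,3,3-trimethylcyclohexyl]oxy}triethylsilane
Conditions: N-iodosuccinimide, 2,6-lutidine, (CF3)2CHOH, 0 °C, dark
Reagents that add atoms: N-iodosuccinimide O=C1CCC(=O)N1I
Why: Electrophilic ipso-iododesilylation of the vinylsilane through the β-silyl cation should proceed with retention and place iodine cis to the CMe2 carbon.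

Step 10
Reactants: 12 (2E,5S)-5-[(tert-butyldimethylsilyl)oxy]-3,3-dimethyl-2-[(trimethylsilyl)methylidene]cyclohexan-1-one
Product: 17 (3S,6E)-3-[(tert-butyldimethylsilyl)oxy]-5,5-dimethyl-6-[(trimethylsilyl)methylidene]cyclohex-1-en-1-yl trifluoromethanesulfonate, via potassium dienolate 16 (not isolated)
Conditions: KN(SiMe3)2, THF, −78 °C; then PhNTf2, −78 to −40 °C
Reagents that add atoms: N-phenylbis(trifluoromethanesulfonimide) O=S(=O)(N(c1ccccc1)S(=O)(=O)C(F)(F)F)C(F)(F)F
Why: Enolisation can occur only toward C4, and O-triflation of the dienolate at low temperature (to outrun β-elimination of the silyloxy group) should give the dienyl triflate.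

Step 11
Reactants: 17 (3S,6E)-3-[(tert-butyldimethylsilyl)oxy]-5,5-dimethyl-6-[(trimethylsilyl)methylidene]cyclohex-1-en-1-yl trifluoromethanesulfonate
Product: 18 tert-butyldimethyl{[(1S,4E)-3,5,5-trimethyl-4-[(trimethylsilyl)methylidene]cyclohex-2-en-1-yl]oxy}silane
Conditions: MeMgBr, Fe(acac)3 (5 mol %), THF/NMP, −30 to 0 °C
Reagents that add atoms: methylmagnesium bromide C[Mg]Br
Why: Fe(acac)3-catalysed Kumada-type coupling of the enol triflate with the methyl Grignard reagent installs the C5 methyl and with it the C4=C5 bond of ring A, without touching the vinylsilane.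

Step 12
Reactants: 18 tert-butyldimethyl{[(1S,4E)-3,5,5-trimethyl-4-[(trimethylsilyl)methylidene]cyclohex-2-en-1-yl]oxy}silane
Product: 19 tert-butyl{[(1S,4E)-4-(iodomethylidene)-3,5,5-trimethylcyclohex-2-en-1-yl]oxy}dimethylsilane
Conditions: N-iodosuccinimide, 2,6-lutidine, (CF3)2CHOH, 0 °C, dark
Reagents that add atoms: N-iodosuccinimide O=C1CCC(=O)N1I
Why: Ipso-iododesilylation of the dienylsilane (β-silyl, allyl-stabilised cation) should give the dienyl iodide with retention, iodine cis to the CMe2 carbon (6E).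

Step 13
Reactants: 20 1,4-bis(trimethylsilyl)buta-1,3-diyne
Product: 22 (buta-1,3-diyn-1-yl)trimethylsilane, via lithium butadiynide 21 (not isolated)
Conditions: MeLi·LiBr (1.0 equiv), Et2O, 0 °C to rt; then saturated aq. NH4Cl
Reagents that add atoms: none
Why: Selective mono-desilylation of the bis-silyl diyne with one equivalent of methyllithium gives the lithium diynide, which is protonated on work-up.

Step 14
Reactants: 22 (buta-1,3-diyn-1-yl)trimethylsilane
Product: 24 [(3E)-4-iodobut-3-en-1-yn-1-yl]trimethylsilane, via alkenylzirconocene 23 (not isolated)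
Conditions: Cp2Zr(H)Cl, THF, rt, dark; then I2, 0 °C
Reagents that add atoms: iodine II
Why: Hydrozirconation adds H and Zr syn to the terminal alkyne only (Zr on the terminal carbon), and iodinolysis with retention should give the (E)-iodoenyne.

Step 15
Reactants: 24 [(3E)-4-iodobut-3-en-1-yn-1-yl]trimethylsilane; 25 propyne
Product: 26 [(3E)-hept-3-ene-1,5-diyn-1-yl]trimethylsilane
Conditions: PdCl2(PPh3)2 (2 mol %), CuI (4 mol %), Et3N, THF, 0 °C to rt
Reagents that add atoms: none
Why: Sonogashira coupling of the alkenyl iodide with propyne proceeds with retention of the E geometry.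

Step 16
Reactants: 26 [(3E)-hept-3-ene-1,5-diyn-1-yl]trimethylsilane
Product: 27 (3E)-hept-3-ene-1,5-diyne
Conditions: K2CO3 (10 mol %), MeOH, 0 °C; kept as a pentane solution
Reagents that add atoms: none
Why: Carbonate-catalysed methanolysis of the alkynyl–silicon bond frees the terminal alkyne.

Step 17
Reactants: 27 (3E)-hept-3-ene-1,5-diyne
Product: 28 dimethyl[(1E,3E)-2-methylhepta-1,3-dien-5-yn-1-yl]alumane (prepared once; used as a THF stock solution)
Conditions: Me3Al (2 equiv), Cp2ZrCl2 (25 mol %), ClCH2CH2Cl, rt; volatiles removed in vacuo; residue dissolved in THF and divided into two equal portions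
Reagents that add atoms: trimethylaluminium C[Al](C)C
Why: Negishi Cp2ZrCl2-catalysed carboalumination adds Me and Al syn across the terminal alkyne only (methyl on the internal carbon, the future C9 or C9'), leaving the internal 2-alkyne untouched, so one batch of the (E)-alkenylalane serves both ring couplings.

Step 18
Reactants: 28 dimethyl[(1E,3E)-2-methylhepta-1,3-dien-5-yn-1-yl]alumane; 19 tert-butyl{[(1S,4E)-4-(iodomethylidene)-3,5,5-trimethylcyclohex-2-en-1-yl]oxy}dimethylsilane
Product: 29 tert-butyldimethyl{[(1S,4E)-3,5,5-trimethyl-4-[(2E,4E)-3-methylocta-2,4-dien-6-yn-1-ylidene]cyclohex-2-en-1-yl]oxy}silane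
Conditions: first portion of the stock solution of 28, Pd(PPh3)4 (5 mol %), ZnCl2 (20 mol %), THF, rt, dark
Reagents that add atoms: none
Why: Negishi alkenyl–alkenyl coupling of the alkenylalane with the alkenyl iodide under Pd(PPh3)4/ZnCl2 co-catalysis should form C7–C8 with retention at both partners (6E, 8E).

Step 19
Reactants: 28 dimethyl[(1E,3E)-2-methylhepta-1,3-dien-5-yn-1-yl]alumane; 15 {[(1R,2E,5S)-5-[(tert-butyldimethylsilyl)oxy]-2-(iodomethylidene)-1,3,3-trimethylcyclohexyl]oxy}triethylsilane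
Product: 30 triethyl{[(1R,2E,5S)-5-[(tert-butyldimethylsilyl)oxy]-1,3,3-trimethyl-2-[(2E,4E)-3-methylocta-2,4-dien-6-yn-1-ylidene]cyclohexyl]oxy}silane
Conditions: second portion of the stock solution of 28, Pd(PPh3)4 (5 mol %), ZnCl2 (20 mol %), THF, rt, dark
Reagents that add atoms: none
Why: The same Negishi alkenylalane coupling under Pd(PPh3)4/ZnCl2 co-catalysis attaches the C8'–C13' chain to ring B with retention (6'E, 8'E); the tertiary and secondary hydroxyls are silylated, so the alane is not protonated.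

Step 20
Reactants: 29 tert-butyldimethyl{[(1S,4E)-3,5,5-trimethyl-4-[(2E,4E)-3-methylocta-2,4-dien-6-yn-1-ylidene]cyclohex-2-en-1-yl]oxy}silane
Product: 32 tert-butyl{[(1S,4E)-4-[(2E,4E,6E)-7-iodo-3-methylocta-2,4,6-trien-1-ylidene]-3,5,5-trimethylcyclohex-2-en-1-yl]oxy}dimethylsilane, via alkenylzirconocene 31 (not isolated)
Conditions: Cp2Zr(H)Cl (2 equiv), THF, 45 °C, dark; then I2, THF, −78 °C
Reagents that add atoms: iodine II
Why: Hydrozirconation of the 2-alkyne with excess reagent under equilibrating conditions should place Zr on the less hindered methyl-bearing carbon C13 by syn addition, and iodinolysis with retention gives the (12E)-iodide with iodine trans to C11.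

Step 21
Reactants: 30 triethyl{[(1R,2E,5S)-5-[(tert-butyldimethylsilyl)oxy]-1,3,3-trimethyl-2-[(2E,4E)-3-methylocta-2,4-dien-6-yn-1-ylidene]cyclohexyl]oxy}silane; 24 [(3E)-4-iodobut-3-en-1-yn-1-yl]trimethylsilane
Product: 34 {[(1R,2E,5S)-5-[(tert-butyldimethylsilyl)oxy]-2-[(2E,4E,6E,8E)-3,7-dimethyl-11-(trimethylsilyl)undeca-2,4,6,8-tetraen-10-yn-1-ylidene]-1,3,3-trimethylcyclohexyl]oxy}triethylsilane, via alkenylzirconocene 33 (not isolated)
Conditions: Cp2Zr(H)Cl (2 equiv), THF, 45 °C, dark; then 24, Pd(PPh3)4 (5 mol %), ZnCl2 (20 mol %), THF, rt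
Reagents that add atoms: none
Why: The same regioselective syn-hydrozirconation puts Zr on C13', and Negishi coupling with the (E)-iodoenyne under Pd(PPh3)4/ZnCl2 co-catalysis should form C13'–C14' with retention, adding the C14'=C15' alkene and the masked C14≡C15 alkyne.

Step 22
Reactants: 34 {[(1R,2E,5S)-5-[(tert-butyldimethylsilyl)oxy]-2-[(2E,4E,6E,8E)-3,7-dimethyl-11-(trimethylsilyl)undeca-2,4,6,8-tetraen-10-yn-1-ylidene]-1,3,3-trimethylcyclohexyl]oxy}triethylsilane
Product: 35 {[(1R,2E,5S)-5-[(tert-butyldimethylsilyl)oxy]-2-[(2E,4E,6E,8E)-3,7-dimethylundeca-2,4,6,8-tetraen-10-yn-1-ylidene]-1,3,3-trimethylcyclohexyl]oxy}triethylsilane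
Conditions: K2CO3, MeOH/THF, 0 °C to rt, dark
Reagents that add atoms: none
Why: Carbonate-catalysed methanolysis should remove only the alkynyl silyl group; the secondary tert-butyldimethylsilyl and tertiary triethylsilyl ethers survive.

Step 23
Reactants: 35 {[(1R,2E,5S)-5-[(tert-butyldimethylsilyl)oxy]-2-[(2E,4E,6E,8E)-3,7-dimethylundeca-2,4,6,8-tetraen-10-yn-1-ylidene]-1,3,3-trimethylcyclohexyl]oxy}triethylsilane; 32 tert-butyl{[(1S,4E)-4-[(2E,4E,6E)-7-iodo-3-methylocta-2,4,6-trien-1-ylidene]-3,5,5-trimethylcyclohex-2-en-1-yl]oxy}dimethylsilane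
Product: 37 tris-silyl ether of the target (3-O-tert-butyldimethylsilyl; 3'-O-tert-butyldimethylsilyl; 5'-O-triethylsilyl), via alkenylzirconocene 36 (not isolated)
Conditions: Cp2Zr(H)Cl (1.1 equiv), THF, rt, dark; then 32, Pd(PPh3)4 (5 mol %), ZnCl2 (20 mol %), THF, rt, dark
Reagents that add atoms: none
Why: Cp2Zr(H)Cl adds H and Zr syn across the terminal C14≡C15 alkyne of 35 with Zr on the terminal carbon, so the (E)-C14=C15 alkene and the C14 nucleophile are created together; zerovalent palladium then inserts into the C13–I bond of 32 with retention, the alkenyl group passes from zirconium via zinc to palladium, and reductive elimination forms the C13–C14 bond. The closest known reaction type is the Negishi hydrozirconation followed by alkenyl–alkenyl coupling under Pd(PPh3)4/ZnCl2 co-catalysis, as used for all-E oligoenes. No ring is closed and no stereocentre is formed; the C12=C13 geometry comes from the iodide and the C14=C15 geometry from the syn addition, both carried through with retention. The step needs hydrometallation of the single alkyne in the presence of five conjugated C=C bonds, which internal conjugated alkenes allow because they do not react with Cp2Zr(H)Cl at room temperature, and it needs all three hydroxyls masked so that the organometallic is not protonated. Exclusion of light and acid keeps the all-E chain and the allylic C–O bonds intact.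

Step 24
Reactants: 37 tris-silyl ether of the target
Product: 38 target retro-carotenoid triol (3S; 3'S,5'R; 6E; 6'E; all-E chain)
Conditions: Bu4NF, THF, 0 °C to rt, dark; aqueous work-up
Reagents that add atoms: none
Why: Fluoride-mediated desilylation cleaves all three silyl ethers under non-acidic conditions, which should spare the acid-labile tertiary allylic C5' alcohol and the allylic C3 alcohol and leave the polyene geometry untouched.

Compound list
1 | 2,2-dimethylpent-4-enal | C=CCC(C)(C)C=O | starting material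
2 | 3,3-dimethylhex-5-en-1-yne | C#CC(C)(C)CC=C | intermediate
3 | lithium 3,3-dimethylhex-5-en-1-yn-1-ide | [Li]C#CC(C)(C)CC=C | intermediate
4 | trimethyl(3,3-dimethylhex-5-en-1-yn-1-yl)silane | C[Si](C)(C)C#CC(C)(C)CC=C | intermediate
5 | 3-[2,2-dimethyl-4-(trimethylsilyl)but-3-yn-1-yl]-1,2,4-trioxolane | C[Si](C)(C)C#CC(C)(C)CC1OCOO1 | intermediate
6 | 3,3-dimethyl-5-(trimethylsilyl)pent-4-ynal | C[Si](C)(C)C#CC(C)(C)CC=O | intermediate
7 | ethyl diazoacetate | CCOC(=O)C=[N+]=[N-] | starting material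
8 | ethyl 5,5-dimethyl-3-oxo-7-(trimethylsilyl)hept-6-ynoate | CCOC(=O)CC(=O)CC(C)(C)C#C[Si](C)(C)C | intermediate
9 | ethyl (3S)-3-hydroxy-5,5-dimethyl-7-(trimethylsilyl)hept-6-ynoate | CCOC(=O)C[C@@H](O)CC(C)(C)C#C[Si](C)(C)C | intermediate
10 | ethyl (3S)-3-[(tert-butyldimethylsilyl)oxy]-5,5-dimethyl-7-(trimethylsilyl)hept-6-ynoate | CCOC(=O)C[C@@H](O[Si](C)(C)C(C)(C)C)CC(C)(C)C#C[Si](C)(C)C | intermediate
11 | ethoxydi(propan-2-yloxy){(Z)-[(4S)-4-[(tert-butyldimethylsilyl)oxy]-6,6-dimethyl-2-oxocyclohexylidene](trimethylsilyl)methyl}titanium | CCO[Ti](OC(C)C)(OC(C)C)/C(=C1\C(=O)C[C@@H](O[Si](C)(C)C(C)(C)C)CC1(C)C)[Si](C)(C)C | intermediate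
12 | (2E,5S)-5-[(tert-butyldimethylsilyl)oxy]-3,3-dimethyl-2-[(trimethylsilyl)methylidene]cyclohexan-1-one | C[Si](C)(C)/C=C1/C(=O)C[C@@H](O[Si](C)(C)C(C)(C)C)CC1(C)C | intermediate
13 | lithium (1R,2E,5S)-5-[(tert-butyldimethylsilyl)oxy]-1,3,3-trimethyl-2-[(trimethylsilyl)methylidene]cyclohexan-1-olate | C[Si](C)(C)/C=C1/[C@](C)(O[Li])C[C@@H](O[Si](C)(C)C(C)(C)C)CC1(C)C | intermediate
14 | triethyl{[(1R,2E,5S)-5-[(tert-butyldimethylsilyl)oxy]-1,3,3-trimethyl-2-[(trimethylsilyl)methylidene]cyclohexyl]oxy}silane | C[Si](C)(C)/C=C1/[C@](C)(O[Si](CC)(CC)CC)C[C@@H](O[Si](C)(C)C(C)(C)C)CC1(C)C | intermediate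
15 | {[(1R,2E,5S)-5-[(tert-butyldimethylsilyl)oxy]-2-(iodomethylidene)-1,3,3-trimethylcyclohexyl]oxy}triethylsilane | I/C=C1/[C@](C)(O[Si](CC)(CC)CC)C[C@@H](O[Si](C)(C)C(C)(C)C)CC1(C)C | intermediate
16 | potassium (3S,6E)-3-[(tert-butyldimethylsilyl)oxy]-5,5-dimethyl-6-[(trimethylsilyl)methylidene]cyclohex-1-en-1-olate | C[Si](C)(C)/C=C1/C(O[K])=C[C@@H](O[Si](C)(C)C(C)(C)C)CC1(C)C | intermediate
17 | (3S,6E)-3-[(tert-butyldimethylsilyl)oxy]-5,5-dimethyl-6-[(trimethylsilyl)methylidene]cyclohex-1-en-1-yl trifluoromethanesulfonate | C[Si](C)(C)/C=C1/C(OS(=O)(=O)C(F)(F)F)=C[C@@H](O[Si](C)(C)C(C)(C)C)CC1(C)C | intermediate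
18 | tert-butyldimethyl{[(1S,4E)-3,5,5-trimethyl-4-[(trimethylsilyl)methylidene]cyclohex-2-en-1-yl]oxy}silane | C[Si](C)(C)/C=C1/C(C)=C[C@@H](O[Si](C)(C)C(C)(C)C)CC1(C)C | intermediate
19 | tert-butyl{[(1S,4E)-4-(iodomethylidene)-3,5,5-trimethylcyclohex-2-en-1-yl]oxy}dimethylsilane | I/C=C1/C(C)=C[C@@H](O[Si](C)(C)C(C)(C)C)CC1(C)C | intermediate
20 | 1,4-bis(trimethylsilyl)buta-1,3-diyne | C[Si](C)(C)C#CC#C[Si](C)(C)C | starting material
21 | lithium 4-(trimethylsilyl)buta-1,3-diyn-1-ide | [Li]C#CC#C[Si](C)(C)C | intermediate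
22 | (buta-1,3-diyn-1-yl)trimethylsilane | C#CC#C[Si](C)(C)C | intermediate
23 | chlorobis(cyclopentadienyl)[(1E)-4-(trimethylsilyl)but-1-en-3-yn-1-yl]zirconium | C[Si](C)(C)C#C/C=C/[Zr](Cl)(C1C=CC=C1)C1C=CC=C1 | intermediate
24 | [(3E)-4-iodobut-3-en-1-yn-1-yl]trimethylsilane | C[Si](C)(C)C#C/C=C/I | intermediate
25 | propyne | CC#C | starting material
26 | [(3E)-hept-3-ene-1,5-diyn-1-yl]trimethylsilane | CC#C/C=C/C#C[Si](C)(C)C | intermediate
27 | (3E)-hept-3-ene-1,5-diyne | CC#C/C=C/C#C | intermediate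
28 | dimethyl[(1E,3E)-2-methylhepta-1,3-dien-5-yn-1-yl]alumane | C[Al](C)/C=C(C)/C=C/C#CC | intermediate
29 | tert-butyldimethyl{[(1S,4E)-3,5,5-trimethyl-4-[(2E,4E)-3-methylocta-2,4-dien-6-yn-1-ylidene]cyclohex-2-en-1-yl]oxy}silane | CC#C/C=C/C(C)=C/C=C1/C(C)=C[C@@H](O[Si](C)(C)C(C)(C)C)CC1(C)C | intermediate
30 | triethyl{[(1R,2E,5S)-5-[(tert-butyldimethylsilyl)oxy]-1,3,3-trimethyl-2-[(2E,4E)-3-methylocta-2,4-dien-6-yn-1-ylidene]cyclohexyl]oxy}silane | CC#C/C=C/C(C)=C/C=C1/[C@](C)(O[Si](CC)(CC)CC)C[C@@H](O[Si](C)(C)C(C)(C)C)CC1(C)C | intermediate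
31 | alkenylzirconocene chloride from 29, Cp2ZrCl on C13 of the new (12E)-alkene (Zr trans to C11) | Cl[Zr](C1C=CC=C1)(C1C=CC=C1)/C(C)=C/C=C/C(C)=C/C=C1/C(C)=C[C@@H](O[Si](C)(C)C(C)(C)C)CC1(C)C | intermediate
32 | tert-butyl{[(1S,4E)-4-[(2E,4E,6E)-7-iodo-3-methylocta-2,4,6-trien-1-ylidene]-3,5,5-trimethylcyclohex-2-en-1-yl]oxy}dimethylsilane | I/C(C)=C/C=C/C(C)=C/C=C1/C(C)=C[C@@H](O[Si](C)(C)C(C)(C)C)CC1(C)C | intermediate
33 | alkenylzirconocene chloride from 30, Cp2ZrCl on C13' of the new (12'E)-alkene (Zr trans to C11') | Cl[Zr](C1C=CC=C1)(C1C=CC=C1)/C(C)=C/C=C/C(C)=C/C=C1/[C@](C)(O[Si](CC)(CC)CC)C[C@@H](O[Si](C)(C)C(C)(C)C)CC1(C)C | intermediate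
34 | {[(1R,2E,5S)-5-[(tert-butyldimethylsilyl)oxy]-2-[(2E,4E,6E,8E)-3,7-dimethyl-11-(trimethylsilyl)undeca-2,4,6,8-tetraen-10-yn-1-ylidene]-1,3,3-trimethylcyclohexyl]oxy}triethylsilane | C[Si](C)(C)C#C/C=C/C(C)=C/C=C/C(C)=C/C=C1/[C@](C)(O[Si](CC)(CC)CC)C[C@@H](O[Si](C)(C)C(C)(C)C)CC1(C)C | intermediate
35 | {[(1R,2E,5S)-5-[(tert-butyldimethylsilyl)oxy]-2-[(2E,4E,6E,8E)-3,7-dimethylundeca-2,4,6,8-tetraen-10-yn-1-ylidene]-1,3,3-trimethylcyclohexyl]oxy}triethylsilane | C#C/C=C/C(C)=C/C=C/C(C)=C/C=C1/[C@](C)(O[Si](CC)(CC)CC)C[C@@H](O[Si](C)(C)C(C)(C)C)CC1(C)C | intermediate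
36 | alkenylzirconocene chloride from 35, Cp2ZrCl on C14 of the new (E)-C14=C15 alkene | Cl[Zr](C1C=CC=C1)(C1C=CC=C1)/C=C/C=C/C(C)=C/C=C/C(C)=C/C=C1/[C@](C)(O[Si](CC)(CC)CC)C[C@@H](O[Si](C)(C)C(C)(C)C)CC1(C)C | intermediate
37 | tris-silyl ether of the target (3-O- and 3'-O-tert-butyldimethylsilyl, 5'-O-triethylsilyl) | CC1=C[C@@H](O[Si](C)(C)C(C)(C)C)CC(C)(C)\C1=C/C=C(C)/C=C/C=C(C)/C=C/C=C/C(C)=C/C=C/C(C)=C/C=C1\C(C)(C)C[C@H](O[Si](C)(C)C(C)(C)C)C[C@@]1(C)O[Si](CC)(CC)CC | intermediate
38 | target retro-carotenoid triol (3S; 3'S,5'R; 6E; 6'E; all-E chain) | CC1=C[C@@H](O)CC(C)(C)\C1=C/C=C(C)/C=C/C=C(C)/C=C/C=C/C(C)=C/C=C/C(C)=C/C=C1\C(C)(C)C[C@H](O)C[C@@]1(C)O | target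

Total step count: 24 steps.
Longest linear sequence: 14 steps (steps 1–9, 19, 21, 22, 23, 24; the ring A branch through steps 1–7, 10–12, 18, 20, 23, 24 is equally long).

Steps most likely to fail

Step 7 (ring closure mediated by Ti(OiPr)4/i-PrMgCl). Complexation of the alkyne, which is flanked by a silyl group and a quaternary carbon, may be slow, so that the Grignard reagent or divalent titanium attacks the ester or the product ketone instead. The fallback runs from 10 back to 12 by a Ni(COD)2-catalysed reductive alkyne–aldehyde cyclisation. Reduction of 10 with i-Bu2AlH at −78 °C would give (3S)-3-[(tert-butyldimethylsilyl)oxy]-5,5-dimethyl-7-(trimethylsilyl)hept-6-ynal F1. Ni(COD)2/PBu3 with Et3SiH adds the carbonyl carbon and hydride syn across the alkyne, so the exocyclic geometry is the same, and would give tert-butyldimethyl{[(1S,4E)-3,3-dimethyl-5-[(triethylsilyl)oxy]-4-[(trimethylsilyl)methylidene]cyclohexyl]oxy}silane F2 as a mixture of carbinol epimers. Pyridinium p-toluenesulfonate in MeOH would remove the secondary triethylsilyl group selectively to give (2E,5S)-5-[(tert-butyldimethylsilyl)oxy]-3,3-dimethyl-2-[(trimethylsilyl)methylidene]cyclohexan-1-ol F3, and Dess–Martin oxidation returns ketone 12.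

Step 20 (hydrozirconation–iodination of the 2-alkyne). Addition of H–Zr to the conjugated internal alkyne may be incompletely regioselective, and iodine may isomerise or degrade the tetraene. The fallback runs from 19 to 37 and builds C13 from a 1,1-dibromoalkene, so no internal alkyne is hydrometallated on the ring A side. Carboalumination of (2E)-pent-2-en-4-yn-1-ol (excess Me3Al, Cp2ZrCl2) would give {(1E,3E)-5-[(dimethylalumanyl)oxy]-2-methylpenta-1,3-dien-1-yl}dimethylalumane F4. Coupling of this alane with 19 (Pd(PPh3)4, ZnCl2) and aqueous work-up would give (2E,4E,6E)-6-{(4S)-4-[(tert-butyldimethylsilyl)oxy]-2,6,6-trimethylcyclohex-2-en-1-ylidene}-4-methylhexa-2,4-dien-1-ol F5. MnO2 oxidation would give (2E,4E,6E)-6-{(4S)-4-[(tert-butyldimethylsilyl)oxy]-2,6,6-trimethylcyclohex-2-en-1-ylidene}-4-methylhexa-2,4-dienal F6. Ramirez olefination (CBr4, PPh3, Et3N) would give tert-butyl{[(1S,4E)-4-[(2E,4E)-7,7-dibromo-3-methylhepta-2,4,6-trien-1-ylidene]-3,5,5-trimethylcyclohex-2-en-1-yl]oxy}dimethylsilane F7. Trans-selective Negishi mono-alkenylation of this dibromide with alkenylzirconocene 36, made from 35 as in step 23 (PdCl2(DPEphos), ZnCl2), replaces the bromine trans to C11 and forms the C13–C14 bond, giving the (12Z)-13-bromo-13-demethyl analogue of 37 F8. Methylation of the remaining C–Br bond with retention (Me2Zn, Pd(t-Bu3P)2) gives 37.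

Step 23 (key coupling). The polyenyl zirconocene may be protonated or decompose before transmetallation, or the partners may homocouple. The fallback runs from 35 to 37 by Suzuki–Miyaura coupling of an isolable boronate. Hydroboration of 35 with pinacolborane (Cp2Zr(H)Cl 5 mol %, Et3N) would give the (E)-alkenyl pinacolboronate of 35 (boron on C14) F9, which is coupled with 32 (Pd(PPh3)4, aqueous NaOH, THF, rt) to give 37.

Further compounds
F1 | step 7 | (3S)-3-[(tert-butyldimethylsilyl)oxy]-5,5-dimethyl-7-(trimethylsilyl)hept-6-ynal | O=CC[C@@H](O[Si](C)(C)C(C)(C)C)CC(C)(C)C#C[Si](C)(C)C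
F2 | step 7 | tert-butyldimethyl{[(1S,4E)-3,3-dimethyl-5-[(triethylsilyl)oxy]-4-[(trimethylsilyl)methylidene]cyclohexyl]oxy}silane (both C5 epimers) | C[Si](C)(C)/C=C1/C(O[Si](CC)(CC)CC)C[C@@H](O[Si](C)(C)C(C)(C)C)CC1(C)C
F3 | step 7 | (2E,5S)-5-[(tert-butyldimethylsilyl)oxy]-3,3-dimethyl-2-[(trimethylsilyl)methylidene]cyclohexan-1-ol (both C1 epimers) | C[Si](C)(C)/C=C1/C(O)C[C@@H](O[Si](C)(C)C(C)(C)C)CC1(C)C
F4 | step 20 | {(1E,3E)-5-[(dimethylalumanyl)oxy]-2-methylpenta-1,3-dien-1-yl}dimethylalumane | C[Al](C)/C=C(C)/C=C/CO[Al](C)C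
F5 | step 20 | (2E,4E,6E)-6-{(4S)-4-[(tert-butyldimethylsilyl)oxy]-2,6,6-trimethylcyclohex-2-en-1-ylidene}-4-methylhexa-2,4-dien-1-ol | OC/C=C/C(C)=C/C=C1/C(C)=C[C@@H](O[Si](C)(C)C(C)(C)C)CC1(C)C
F6 | step 20 | (2E,4E,6E)-6-{(4S)-4-[(tert-butyldimethylsilyl)oxy]-2,6,6-trimethylcyclohex-2-en-1-ylidene}-4-methylhexa-2,4-dienal | O=C/C=C/C(C)=C/C=C1/C(C)=C[C@@H](O[Si](C)(C)C(C)(C)C)CC1(C)C
F7 | step 20 | tert-butyl{[(1S,4E)-4-[(2E,4E)-7,7-dibromo-3-methylhepta-2,4,6-trien-1-ylidene]-3,5,5-trimethylcyclohex-2-en-1-yl]oxy}dimethylsilane | BrC(Br)=C/C=C/C(C)=C/C=C1/C(C)=C[C@@H](O[Si](C)(C)C(C)(C)C)CC1(C)C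
F8 | step 20 | (12Z)-13-bromo-13-demethyl analogue of 37 | CC1=C[C@@H](O[Si](C)(C)C(C)(C)C)CC(C)(C)\C1=C/C=C(C)/C=C/C=C(Br)/C=C/C=C/C(C)=C/C=C/C(C)=C/C=C1\C(C)(C)C[C@H](O[Si](C)(C)C(C)(C)C)C[C@@]1(C)O[Si](CC)(CC)CC
F9 | step 23 | (E)-alkenyl pinacolboronate of 35 (boron on C14) | CC1(C)OB(/C=C/C=C/C(C)=C/C=C/C(C)=C/C=C2/[C@](C)(O[Si](CC)(CC)CC)C[C@@H](O[Si](C)(C)C(C)(C)C)CC2(C)C)OC1(C)C
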